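## Retrosynthetic overview

- **Feature:** each pyran ring holds an O1–C2(H)(catechol) carbon of the same spatial sense (2S in the 3-deoxy upper unit, 2R in the lower flavan-3-ol unit; only the CIP priorities differ), next to a bond that can be an alkene: C3–C4 in the upper ring, C3'–C4' in the lower ring.
- **Endgame:** target 21 ⇐ hydrogenation of C3=C4 anti to the C2 aryl (sets C4) with debenzylation ⇐ hydroboration of C3'=C4' (sets C3' trans to C2') ⇐ bis(2H-chromene) 18.
- **Key disconnection:** 18 ⇐ double ring-closing metathesis of tetraene 16, lower pyran first (C3'=C4'), then upper pyran (C3=C4).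
- **Stereocentres C2/C2':** 16 ⇐ double Ir-catalysed asymmetric allylic etherification of bisphenol 11 with cinnamyl carbonate 15.
- **Core:** 11 ⇐ aryllithium of D-ring bromostyrene 5 + A-ring ketone 7 (addition, then dehydration builds the C4–C8' bond and the C4=CH2 alkene); temporary O-allyl groups, permanent benzyl ethers.

Key step: step 12

Assumption 1: the (Sa,Sc,Sc) antipode of the BINOL/bis(1-phenylethyl)amine phosphoramidite is taken to give the (S)-1-arylallyl ethers; if the sense of induction is the opposite, its enantiomer is used.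

Assumption 2: bromination in step 2 is taken to occur ortho to the free hydroxyl (C3), as is usual for 2-hydroxy-4,6-dialkoxyaryl carbonyl compounds. This is to be confirmed by NOE: the remaining ring proton should show contacts to both OCH2Ph groups.

## Route

Step 1
Reactants: 1 2,4,6-trihydroxybenzaldehyde
Product: 2 4,6-bis(benzyloxy)-2-hydroxybenzaldehyde
Conditions: BnBr (2.1 equiv), K2CO3, DMF, 0 °C → rt
Reagents that add atoms: benzyl bromide, BrCc1ccccc1
Why: Williamson etherification in which the 4-OH and one ortho OH are alkylated while the remaining ortho OH, hydrogen-bonded to the formyl group, should stay free with two equivalents of halide.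

Step 2
Reactants: 2 4,6-bis(benzyloxy)-2-hydroxybenzaldehyde
Product: 3 4,6-bis(benzyloxy)-3-bromo-2-hydroxybenzaldehyde
Conditions: NBS (1.0 equiv), CH2Cl2, −20 → 0 °C
Reagents that add atoms: N-bromosuccinimide, O=C1CCC(=O)N1Br
Why: Electrophilic aromatic bromination, expected at C3 (ortho to the free OH, para to the 6-benzyloxy group) and not at C5, which is flanked by two benzyloxy groups.

Step 3
Reactants: 3 4,6-bis(benzyloxy)-3-bromo-2-hydroxybenzaldehyde
Product: 4 2-(allyloxy)-4,6-bis(benzyloxy)-3-bromobenzaldehyde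
Conditions: allyl bromide, K2CO3, DMF, 50 °C
Reagents that add atoms: allyl bromide, C=CCBr
Why: Williamson O-allylation of the phenoxide installs a temporary group that tolerates organolithium chemistry and is later removed under neutral conditions.

Step 4
Reactants: 4 2-(allyloxy)-4,6-bis(benzyloxy)-3-bromobenzaldehyde
Product: 5 3-(allyloxy)-1,5-bis(benzyloxy)-2-bromo-4-ethenylbenzene
Conditions: Ph3PCH3Br, KOtBu, THF, 0 °C → rt
Reagents that add atoms: methyltriphenylphosphonium bromide, C[P+](c1ccccc1)(c1ccccc1)c1ccccc1.[Br-]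
Why: Wittig methylenation of the non-enolisable aldehyde gives the C4a' vinyl group that will become C4' of the lower ring.

Step 5
Reactants: 6 1-[4-(benzyloxy)-2-hydroxyphenyl]ethan-1-one
Product: 7 1-[2-(allyloxy)-4-(benzyloxy)phenyl]ethan-1-one
Conditions: allyl bromide, K2CO3, DMF, 60 °C
Reagents that add atoms: allyl bromide, C=CCBr
Why: Williamson O-allylation masks the A-ring phenol so that it does not quench the aryllithium in step 6.

Step 6
Reactants: 5 3-(allyloxy)-1,5-bis(benzyloxy)-2-bromo-4-ethenylbenzene; 7 1-[2-(allyloxy)-4-(benzyloxy)phenyl]ethan-1-one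
Product: 10 3-(allyloxy)-4-{1-[2-(allyloxy)-4-(benzyloxy)phenyl]ethenyl}-1,5-bis(benzyloxy)-2-ethenylbenzene, via aryllithium 8 (not isolated), via tertiary carbinol 9 (not isolated)
Conditions: 5, n-BuLi, THF, −78 °C; then 7 precomplexed with LaCl3·2LiCl, −78 → −20 °C; aq. NH4Cl; crude 9, MsCl, Et3N, CH2Cl2, 0 °C → rt
Reagents that add atoms: none
Why: Bromine–lithium exchange and 1,2-addition of the aryllithium to the lanthanum-activated ketone (enolisation suppressed) give the diaryl methyl carbinol, and its O-sulfonylation triggers E1 loss to the only possible alkene, the 1,1-diarylethylene, without acid that would attack the electron-rich styrene.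

Step 7
Reactants: 10 3-(allyloxy)-4-{1-[2-(allyloxy)-4-(benzyloxy)phenyl]ethenyl}-1,5-bis(benzyloxy)-2-ethenylbenzene
Product: 11 3,5-bis(benzyloxy)-2-{1-[4-(benzyloxy)-2-hydroxyphenyl]ethenyl}-6-ethenylphenol
Conditions: Pd(PPh3)4 (5 mol%), morpholine, THF, rt
Reagents that add atoms: none
Why: Tsuji–Trost deallylation: Pd(0) ionises both aryl allyl ethers to π-allyl complexes that morpholine captures, freeing the two phenols under neutral conditions that spare the benzyl ethers and both alkenes.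

Step 8
Reactants: 12 caffeic acid
Product: 13 benzyl (E)-3-[3,4-bis(benzyloxy)phenyl]prop-2-enoate
Conditions: BnBr (3.3 equiv), K2CO3, DMF, 60 °C
Reagents that add atoms: benzyl bromide, BrCc1ccccc1
Why: Exhaustive Williamson/carboxylate alkylation protects the catechol as benzyl ethers and activates the acid as an ester for reduction.

Step 9
Reactants: 13 benzyl (E)-3-[3,4-bis(benzyloxy)phenyl]prop-2-enoate
Product: 14 (E)-3-[3,4-bis(benzyloxy)phenyl]prop-2-en-1-ol
Conditions: DIBAL-H (2.5 equiv), CH2Cl2, −78 → 0 °C; Rochelle salt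
Reagents that add atoms: none
Why: DIBAL-H reduces the enoate in 1,2-fashion to the allylic alcohol without touching the E alkene.

Step 10
Reactants: 14 (E)-3-[3,4-bis(benzyloxy)phenyl]prop-2-en-1-ol
Product: 15 (E)-3-[3,4-bis(benzyloxy)phenyl]prop-2-en-1-yl methyl carbonate
Conditions: ClCO2Me, pyridine, CH2Cl2, 0 °C
Reagents that add atoms: methyl chloroformate, COC(=O)Cl
Why: Acylation of the primary allylic alcohol gives the linear carbonate, the standard electrophile for iridium-catalysed allylic substitution.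

Step 11
Reactants: 11 3,5-bis(benzyloxy)-2-{1-[4-(benzyloxy)-2-hydroxyphenyl]ethenyl}-6-ethenylphenol; 15 (E)-3-[3,4-bis(benzyloxy)phenyl]prop-2-en-1-yl methyl carbonate
Product: 16 (S,S)-tetraene: 1,5-bis(benzyloxy)-3-{[(1S)-1-(3,4-bis(benzyloxy)phenyl)prop-2-en-1-yl]oxy}-4-{1-[4-(benzyloxy)-2-{[(1S)-1-(3,4-bis(benzyloxy)phenyl)prop-2-en-1-yl]oxy}phenyl]ethenyl}-2-ethenylbenzene
Conditions: 11, LiHMDS (2.05 equiv), THF, 0 °C; 15 (2.6 equiv), [Ir(cod)Cl]2 (4 mol%), (Sa,Sc,Sc)-BINOL/bis(1-phenylethyl)amine phosphoramidite (8 mol%, preactivated with n-PrNH2), THF, rt → 40 °C; aqueous work-up, Et3N-deactivated silica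
Reagents that add atoms: none
Why: Iridium-catalysed asymmetric allylic etherification, in which each lithium phenoxide attacks the aryl-bearing terminus of the (π-allyl)Ir–phosphoramidite complex to give the branched ether; the ligand controls the face of attack at both oxygens and so sets both ether carbons (S) (C2 and C2' of the target), and the minor diastereomers should be removable by chromatography.

Step 12
Reactants: 16 (S,S)-tetraene
Product: 18 (2S)-7-(benzyloxy)-2-[3,4-bis(benzyloxy)phenyl]-4-{(2S)-5,7-bis(benzyloxy)-2-[3,4-bis(benzyloxy)phenyl]-2H-chromen-8-yl}-2H-chromene, via lower-ring-closed triene 17 (not isolated)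
Conditions: Hoveyda–Grubbs second-generation catalyst (5 + 5 mol%), toluene (2 mM), 40 °C then 80 °C, Ar sparge
Reagents that add atoms: none
Why: A ruthenium alkylidene formed at a terminal O-allyl CH=CH2 undergoes [2+2] cycloaddition and cycloreversion through ruthenacyclobutanes, first with the C4a' vinyl group and then, from the second ether, with the 1,1-diarylethylene C4=CH2, each event expelling ethylene. The closest known reactions are ring-closing metathesis of 2-vinylaryl 1-arylallyl ethers to 2-aryl-2H-chromenes and of 2-(allyloxy)aryl 1,1-diarylethylenes to 4-aryl-2H-chromenes, run here in two directions in one substrate. The lower pyran closes by joining C3' to C4' (cis-disubstituted alkene, six-membered ring) and the upper pyran by joining C3 to C4 (trisubstituted alkene, six-membered ring). No stereocentre is created; C2 and C2' are the ether carbons fixed in step 11 and none of their bonds is broken. The selectivity needed is pairing of the D-ring ether with the vinyl group and not with the geminally diaryl-substituted alkene, which the much faster cycloaddition to a monosubstituted alkene should secure; once that ring exists the A-ring ether can reach only the diarylethylene in a six-membered mode. High dilution, moderate heat and removal of ethylene favour the slower second closure over cross-metathesis and keep the aryl allyl ethers below Claisen temperatures.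

Step 13
Reactants: 18 hepta-O-benzyl bis(2H-chromene)
Product: 20 (2R,3S)-5,7-bis(benzyloxy)-2-[3,4-bis(benzyloxy)phenyl]-8-{(2S)-7-(benzyloxy)-2-[3,4-bis(benzyloxy)phenyl]-2H-chromen-4-yl}chroman-3-ol, via alkylborane 19 (not isolated)
Conditions: BH3·THF (1.2 equiv), THF, 0 °C → rt; then 3 M NaOH, 30% H2O2, 0 °C
Reagents that add atoms: hydrogen peroxide, OO
Why: Hydroboration–oxidation of a flav-3-ene: borane adds syn across the cis-disubstituted C3'=C4' bond with boron at C3' and on the face opposite the C2' aryl, and oxidation with retention gives the 2',3'-trans (2R,3S) alcohol, while the trisubstituted C3=C4 alkene, screened by the di-ortho-substituted D ring, should react more slowly.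

Step 14
Reactants: 20 hepta-O-benzyl flavan-3-ol/2H-chromene
Product: 21 (2R,3S)-2-(3,4-dihydroxyphenyl)-8-[(2S,4S)-2-(3,4-dihydroxyphenyl)-7-hydroxychroman-4-yl]chroman-3,5,7-triol (CNP0227165.3)
Conditions: H2 (1–3 atm), 20% Pd(OH)2/C, THF–MeOH (1:1), rt
Reagents that add atoms: none
Why: Heterogeneous hydrogenation should deliver hydrogen to C3=C4 from the face opposite the C2 aryl, placing the C4 aryl cis to it (4S), while hydrogenolysis cleaves the seven benzyl ethers to toluene and the aryl alkyl O1–C2 ethers of the flavan rings are expected to survive as they do in benzylated flavan-3-ols.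

## Compound list

1 | 2,4,6-trihydroxybenzaldehyde | O=Cc1c(O)cc(O)cc1O | starting material
2 | 4,6-bis(benzyloxy)-2-hydroxybenzaldehyde | O=Cc1c(O)cc(OCc2ccccc2)cc1OCc1ccccc1 | intermediate
3 | 4,6-bis(benzyloxy)-3-bromo-2-hydroxybenzaldehyde | O=Cc1c(O)c(Br)c(OCc2ccccc2)cc1OCc1ccccc1 | intermediate
4 | 2-(allyloxy)-4,6-bis(benzyloxy)-3-bromobenzaldehyde | O=Cc1c(OCC=C)c(Br)c(OCc2ccccc2)cc1OCc1ccccc1 | intermediate
5 | 3-(allyloxy)-1,5-bis(benzyloxy)-2-bromo-4-ethenylbenzene | C=Cc1c(OCC=C)c(Br)c(OCc2ccccc2)cc1OCc1ccccc1 | intermediate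
6 | 1-[4-(benzyloxy)-2-hydroxyphenyl]ethan-1-one | CC(=O)c1ccc(OCc2ccccc2)cc1O | starting material
7 | 1-[2-(allyloxy)-4-(benzyloxy)phenyl]ethan-1-one | CC(=O)c1ccc(OCc2ccccc2)cc1OCC=C | intermediate
8 | [2-(allyloxy)-4,6-bis(benzyloxy)-3-ethenylphenyl]lithium (not isolated) | [Li]c1c(OCc2ccccc2)cc(OCc2ccccc2)c(C=C)c1OCC=C | intermediate
9 | 1-[2-(allyloxy)-4-(benzyloxy)phenyl]-1-[2-(allyloxy)-4,6-bis(benzyloxy)-3-ethenylphenyl]ethan-1-ol, racemic (not isolated) | CC(O)(c1ccc(OCc2ccccc2)cc1OCC=C)c1c(OCc2ccccc2)cc(OCc2ccccc2)c(C=C)c1OCC=C | intermediate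
10 | 3-(allyloxy)-4-{1-[2-(allyloxy)-4-(benzyloxy)phenyl]ethenyl}-1,5-bis(benzyloxy)-2-ethenylbenzene | C=C(c1ccc(OCc2ccccc2)cc1OCC=C)c1c(OCc2ccccc2)cc(OCc2ccccc2)c(C=C)c1OCC=C | intermediate
11 | 3,5-bis(benzyloxy)-2-{1-[4-(benzyloxy)-2-hydroxyphenyl]ethenyl}-6-ethenylphenol | C=C(c1ccc(OCc2ccccc2)cc1O)c1c(OCc2ccccc2)cc(OCc2ccccc2)c(C=C)c1O | intermediate
12 | caffeic acid, (E)-3-(3,4-dihydroxyphenyl)prop-2-enoic acid | OC(=O)/C=C/c1ccc(O)c(O)c1 | starting material
13 | benzyl (E)-3-[3,4-bis(benzyloxy)phenyl]prop-2-enoate | O=C(OCc1ccccc1)/C=C/c1ccc(OCc2ccccc2)c(OCc2ccccc2)c1 | intermediate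
14 | (E)-3-[3,4-bis(benzyloxy)phenyl]prop-2-en-1-ol | OC/C=C/c1ccc(OCc2ccccc2)c(OCc2ccccc2)c1 | intermediate
15 | (E)-3-[3,4-bis(benzyloxy)phenyl]prop-2-en-1-yl methyl carbonate | COC(=O)OC/C=C/c1ccc(OCc2ccccc2)c(OCc2ccccc2)c1 | intermediate
16 | (S,S)-tetraene, bis[(1S)-1-(3,4-bis(benzyloxy)phenyl)allyl] ether of 11 | C=C(c1ccc(OCc2ccccc2)cc1O[C@H](c1ccc(OCc2ccccc2)c(OCc2ccccc2)c1)C=C)c1c(OCc2ccccc2)cc(OCc2ccccc2)c(C=C)c1O[C@H](c1ccc(OCc2ccccc2)c(OCc2ccccc2)c1)C=C | intermediate
17 | (2S)-5,7-bis(benzyloxy)-2-[3,4-bis(benzyloxy)phenyl]-8-{1-[4-(benzyloxy)-2-{[(1S)-1-(3,4-bis(benzyloxy)phenyl)prop-2-en-1-yl]oxy}phenyl]ethenyl}-2H-chromene (not isolated) | C=C(c1ccc(OCc2ccccc2)cc1O[C@H](c1ccc(OCc2ccccc2)c(OCc2ccccc2)c1)C=C)c1c(OCc2ccccc2)cc(OCc2ccccc2)c2c1O[C@H](c1ccc(OCc3ccccc3)c(OCc3ccccc3)c1)C=C2 | intermediate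
18 | (2S)-7-(benzyloxy)-2-[3,4-bis(benzyloxy)phenyl]-4-{(2S)-5,7-bis(benzyloxy)-2-[3,4-bis(benzyloxy)phenyl]-2H-chromen-8-yl}-2H-chromene | O(Cc1ccccc1)c1ccc2c(c1)O[C@H](c1ccc(OCc3ccccc3)c(OCc3ccccc3)c1)C=C2c1c(OCc3ccccc3)cc(OCc3ccccc3)c2c1O[C@H](c1ccc(OCc3ccccc3)c(OCc3ccccc3)c1)C=C2 | intermediate
19 | C3'-borane of 18, written as the monoalkylborane, boron trans to the C2' aryl (not isolated) | O(Cc1ccccc1)c1ccc2c(c1)O[C@H](c1ccc(OCc3ccccc3)c(OCc3ccccc3)c1)C=C2c1c(OCc3ccccc3)cc(OCc3ccccc3)c2c1O[C@H](c1ccc(OCc3ccccc3)c(OCc3ccccc3)c1)[C@@H](B)C2 | intermediate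
20 | (2R,3S)-5,7-bis(benzyloxy)-2-[3,4-bis(benzyloxy)phenyl]-8-{(2S)-7-(benzyloxy)-2-[3,4-bis(benzyloxy)phenyl]-2H-chromen-4-yl}chroman-3-ol | O(Cc1ccccc1)c1ccc2c(c1)O[C@H](c1ccc(OCc3ccccc3)c(OCc3ccccc3)c1)C=C2c1c(OCc3ccccc3)cc(OCc3ccccc3)c2c1O[C@H](c1ccc(OCc3ccccc3)c(OCc3ccccc3)c1)[C@@H](O)C2 | intermediate
21 | (2R,3S)-2-(3,4-dihydroxyphenyl)-8-[(2S,4S)-2-(3,4-dihydroxyphenyl)-7-hydroxychroman-4-yl]chroman-3,5,7-triol | Oc1ccc2c(c1)O[C@H](c1ccc(O)c(O)c1)C[C@@H]2c1c(O)cc(O)c2c1O[C@H](c1ccc(O)c(O)c1)[C@@H](O)C2 | target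

## Step count

Total: 14 steps. Longest linear sequence: 10 steps (steps 1, 2, 3, 4, 6, 7, 11, 12, 13, 14).

## Steps most likely to fail

**Step 12 (double ring-closing metathesis).** The cascade may stall after the first closure because the A-ring alkylidene fails to engage the tri-ortho-substituted 1,1-diarylethylene, with cross-metathesis or alkene isomerisation then consuming triene 17. The fallback forms the hindered upper ring by carbonyl addition and keeps metathesis only for the easy lower ring. It sets out from 6 and from aryllithium 8 (made from 5 as in step 6) and returns at 18.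

Ketone 6 is condensed with DMF dimethyl acetal to the enaminone (E)-1-[4-(benzyloxy)-2-hydroxyphenyl]-3-(dimethylamino)prop-2-en-1-one F1. Acid then closes it to 7-(benzyloxy)-4H-chromen-4-one F2. Rh- or Pd-catalysed asymmetric conjugate addition of 3,4-bis(benzyloxy)phenylboronic acid (ligand antipode chosen for 2S) should give (2S)-7-(benzyloxy)-2-[3,4-bis(benzyloxy)phenyl]chroman-4-one F3.

Addition of 8 to F3 (LaCl3·2LiCl, −78 °C) would give the tertiary 4-aryl-flavan-4-ol O-allyl ether F4. Pd(0)/morpholine deallylation gives the phenol carbinol F5, and mild dehydration (PPTS) gives the 4-aryl-2H-chromene phenol F6. Etherification of F6 with 15 under the conditions of step 11 gives the mono (S)-1-arylallyl ether F7. A single ring-closing metathesis onto the C4a' vinyl group then closes the lower ring to 18.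

**Step 11 (double allylic etherification).** The doubly ortho-substituted D-ring phenoxide may attack the allyl–iridium intermediate slowly, giving incomplete conversion, drift to the linear ether, or erosion of enantiopurity by re-ionisation of the branched ether. The fallback delivers each phenoxide inside an ion pair. It sets out from 11 and 14 and returns at 16.

Alcohol 14 is converted with 1,1'-carbonyldiimidazole to (E)-3-[3,4-bis(benzyloxy)phenyl]prop-2-en-1-yl 1H-imidazole-1-carboxylate F8. The disodium salt of 11 is acylated with F8 to the bis(aryl cinnamyl carbonate) F9. Ir/phosphoramidite-catalysed enantioselective decarboxylative allylic etherification of F9 releases each phenoxide next to its own allyl–iridium partner and should give 16.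

**Step 14 (hydrogenation with debenzylation).** The allylic and benzylic O1–C2 bond of the upper ring may undergo hydrogenolytic opening before the hindered alkene is saturated, or the facial selectivity at C4 may be poor. The fallback separates alkene reduction from debenzylation. It sets out from 20 and returns at 21.

Ionic hydrogenation (Et3SiH, CF3CO2H, CH2Cl2, −40 °C) protonates C3 to the doubly benzylic C4 cation. Hydride is expected to enter anti to the C2 aryl, giving the hepta-O-benzyl (2S,4S)-4-arylflavan F10 with no metal surface present. Hydrogenolysis of the benzyl ethers (H2, Pd(OH)2/C) then gives 21.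

## Further compounds

F1 | step 12 | (E)-1-[4-(benzyloxy)-2-hydroxyphenyl]-3-(dimethylamino)prop-2-en-1-one | CN(C)/C=C/C(=O)c1ccc(OCc2ccccc2)cc1O
F2 | step 12 | 7-(benzyloxy)-4H-chromen-4-one | O=c1ccoc2cc(OCc3ccccc3)ccc12
F3 | step 12 | (2S)-7-(benzyloxy)-2-[3,4-bis(benzyloxy)phenyl]chroman-4-one | O(Cc1ccccc1)c1ccc2c(c1)O[C@H](c1ccc(OCc3ccccc3)c(OCc3ccccc3)c1)CC2=O
F4 | step 12 | (2S)-4-[2-(allyloxy)-4,6-bis(benzyloxy)-3-ethenylphenyl]-7-(benzyloxy)-2-[3,4-bis(benzyloxy)phenyl]chroman-4-ol (C4 epimers) | O(Cc1ccccc1)c1ccc2c(c1)O[C@H](c1ccc(OCc3ccccc3)c(OCc3ccccc3)c1)CC2(O)c1c(OCc3ccccc3)cc(OCc3ccccc3)c(C=C)c1OCC=C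
F5 | step 12 | (2S)-7-(benzyloxy)-4-[4,6-bis(benzyloxy)-3-ethenyl-2-hydroxyphenyl]-2-[3,4-bis(benzyloxy)phenyl]chroman-4-ol (C4 epimers) | O(Cc1ccccc1)c1ccc2c(c1)O[C@H](c1ccc(OCc3ccccc3)c(OCc3ccccc3)c1)CC2(O)c1c(OCc3ccccc3)cc(OCc3ccccc3)c(C=C)c1O
F6 | step 12 | 3,5-bis(benzyloxy)-2-{(2S)-7-(benzyloxy)-2-[3,4-bis(benzyloxy)phenyl]-2H-chromen-4-yl}-6-ethenylphenol | O(Cc1ccccc1)c1ccc2c(c1)O[C@H](c1ccc(OCc3ccccc3)c(OCc3ccccc3)c1)C=C2c1c(OCc3ccccc3)cc(OCc3ccccc3)c(C=C)c1O
F7 | step 12 | (1S)-1-[3,4-bis(benzyloxy)phenyl]prop-2-en-1-yl ether of F6 (upper ring closed, lower ring open) | O(Cc1ccccc1)c1ccc2c(c1)O[C@H](c1ccc(OCc3ccccc3)c(OCc3ccccc3)c1)C=C2c1c(OCc3ccccc3)cc(OCc3ccccc3)c(C=C)c1O[C@H](c1ccc(OCc3ccccc3)c(OCc3ccccc3)c1)C=C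
F8 | step 11 | (E)-3-[3,4-bis(benzyloxy)phenyl]prop-2-en-1-yl 1H-imidazole-1-carboxylate | O=C(OC/C=C/c1ccc(OCc2ccccc2)c(OCc2ccccc2)c1)n1ccnc1
F9 | step 11 | bis{(E)-3-[3,4-bis(benzyloxy)phenyl]prop-2-en-1-yl} dicarbonate of bisphenol 11 | C=C(c1ccc(OCc2ccccc2)cc1OC(=O)OC/C=C/c1ccc(OCc2ccccc2)c(OCc2ccccc2)c1)c1c(OCc2ccccc2)cc(OCc2ccccc2)c(C=C)c1OC(=O)OC/C=C/c1ccc(OCc2ccccc2)c(OCc2ccccc2)c1
F10 | step 14 | (2R,3S)-5,7-bis(benzyloxy)-2-[3,4-bis(benzyloxy)phenyl]-8-{(2S,4S)-7-(benzyloxy)-2-[3,4-bis(benzyloxy)phenyl]chroman-4-yl}chroman-3-ol | O(Cc1ccccc1)c1ccc2c(c1)O[C@H](c1ccc(OCc3ccccc3)c(OCc3ccccc3)c1)C[C@@H]2c1c(OCc3ccccc3)cc(OCc3ccccc3)c2c1O[C@H](c1ccc(OCc3ccccc3)c(OCc3ccccc3)c1)[C@@H](O)C2
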